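All runs were generated by integration with made-up constants.

Time comes first, and for "now" you need no estimate: Wednesday's run is this very flask, and at 5.00 min it reads 25.0%, good to 0.5 percentage points.

| flask | Z | temperature | remark | time |
|---|---|---|---|---|
| Wednesday's | 1 M | 0 °C | the very flask that is asked about, followed so far |  |
| Thursday's | 0.67 M | 6 °C | run made earlier |  |
| flask | 1.0 M | 0 °C |  | 5.0 min |

- Wednesday's (time / min: J / %): 0.333: 18.0; 1.00: 29.5; 2.00: 30.7; 2.50: 29.2; 4.00: 26.4; 5.00: 25.0
- Thursday's (time / s: J / %): 10.0: 18.3; 20.0: 28.2; 40.0: 33.4; 60.0: 33.1; 80.0: 33.5; 120: 31.9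

(standard deviation of a reading: 0.5 percentage points)

- alder: at 5.0 min take out 90% of the J then present, then wait 10 min
- elm: at 5.0 min raise the temperature by 20 K, then wait 10 min
- maple: at 5.0 min add Z, 50.0% of the amount charged, then wait 10 min
- oak: change nothing and wait 10 min more

- removed J is counted in
- the analysis behind the earlier runs scatters by 0.5 percentage points, standard deviation
- additions bring no volume worth counting

1. J, in percent of the Z first charged, at 5.0 min
2. what to do for the largest gain in J; "none" if nothing gains more than 2 percentage points (alder / elm / maple / oak / none)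
3. J present, with what was taken out counted in, in percent of the Z first charged, after alder
4. J present, with what was taken out counted in, in percent of the Z first charged, after oak

The choice needs more. At 1.00 min Wednesday's J already reads 29.5%, so the rise is far shorter than the further 10 min. You may therefore treat the exchange as a quasi-equilibrium and ask what it leaves free. Let δ be the dead share of the charge at J's highest reading, which no longer exchanges, and suppose it grows in proportion to concentration. Setting aside Thursday's warmer temperature, the highest readings 30.7% at 1 M and 33.5% at 0.67 M then give δ = 21.7%. So w = 39.2%, the live share, J's part of all that still exchanges, and with 25.0% at 5.00 min the dead share of Wednesday's flask has by then grown to 36.2%.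

Alder banks 22.5%, and w of the live material left regrows as 16.2%, so I count 38.7%. Is δ critical? Setting it to zero gives 40.6%, a shift of 1.9 points, so it matters little. The 25.0% enters twice, in what is banked and in what regrows, so that is the number to know well. Adding Z, its dead share scaled to its smaller amount, brings 16.0% by the same share, more than alder's 14 points, but what alder banks stays out of the slide, so alder comes out ahead if live J keeps less than 90.7% over the 10 min. Between its last two readings Wednesday's J kept 94.7%, so I commit to alder; oak continues that slide, and warming I cannot reckon from these runs.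

The forecast gives 25%, alder, 30% after alder and 14.5% after oak, granting regrowth “if the equilibrium is real”, and its alder count is lower than mine.

The flask gives 25.2% now, and alder is best with a gain of 13 points, against 8.6 points for maple. After alder it counts 38.0%, after oak 22.4%.

    Z ⇌ J (K = 3.50, k = 0.0130 s⁻¹, Ea = 73.0 kJ mol⁻¹, ΔH = 1.00 kJ mol⁻¹)
    Z ⇌ Q (K = 2.60, k = 0.00670 s⁻¹, Ea = 70.0 kJ mol⁻¹, ΔH = 1.00 kJ mol⁻¹)
    J ⇌ Q (k = 0.00210 s⁻¹, Ea = 70.0 kJ mol⁻¹)
    2 Z → D (k = 0.00760 L mol⁻¹ s⁻¹, Ea = 49.0 kJ mol⁻¹)
    J → X (k = 1.80 × 10⁻⁶ s⁻¹, Ea = 93.0 kJ mol⁻¹)
    J ⇌ E (K = 0.920, k = 0.00330 s⁻¹, Ea = 86.0 kJ mol⁻¹, ΔH = −45.0 kJ mol⁻¹)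
    (constants at 0 °C)

In this flask at 5.00 min J is made at 0.404 of the rate it is used up, each taken net. Oak's flask keeps 88.9% of its J over the 10 min. Scaling the regrowth reckoned with w by that gives 14.4%, while the alder count less what was taken out leaves 15.4%.

Now take the neighbour, this flask charged with 0.25 M of Z. Scaled the same way, the dead share at 5.00 min shrinks to 9.05%, and w gives J = 35.7%. The computed value is 32.3%.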